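The data are simulated on assumed constants, and the scatter is random.

**Clock.** In runs at 1 equiv, where both charges move together, time runs on the charged c(coupling partner): bimolecular steps take a time that scales as one over it. The runs allow a test, since Monday's 15.0 min at 0.25 M maps to 5.00 min of Tuesday's, and Monday's substrate, 45.1%, lies between Tuesday's 49.2% and 44.7% on either side of that time.

| setting | Tuesday's | Monday's | birch | alder |
|---|---|---|---|---|
| substrate | 0.75 M | 0.25 M | 0.50 M | 0.50 M |
| coupling partner | 1 equiv | 1 equiv | 1.00 equiv | 4.00 equiv |
| remark | run made earlier | run made earlier |  |  |
| time |  |  | 80 min | 80 min |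

| run | time / min | first product / % | substrate / % |
|---|---|---|---|
| Tuesday's | 4.00 | 6.0 | 49.2 |
| Tuesday's | 8.00 | 3.7 | 44.7 |
| Tuesday's | 12.0 | 3.3 | 42.2 |
| Tuesday's | 15.0 | 3.4 | 41.7 |
| Monday's | 1.33 | 7.6 | 82.7 |
| Monday's | 3.00 | 7.5 | 69.4 |
| Monday's | 6.00 | 5.2 | 57.9 |
| Monday's | 15.0 | 3.5 | 45.1 |

(each reading ± 0.5 percentage points)



- which of these holds the largest part of the substrate at the end of birch (double product / other mono adduct / first product / substrate)
- which of these holds the largest part of the substrate at the end of alder (double product / other mono adduct / first product / substrate)
- amount of first product at the end of birch, in percent of the substrate charged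

**Stall time.** Tuesday's substrate stops near 42.2% by 12.0 min, which points to the coupling partner as limiting reagent. Scaled by c(coupling partner), that reading gives the stall time, the time by which substrate stops falling: 18.0 min for birch.

**Ladder for birch.** Monday's first product stands at 7.6% and 7.5% around its peak, which maps to 0.665 min to 1.50 min. Monday's substrate reading of 57.9% maps to 3.00 min. The stall follows at 18.0 min, shorter than the 80 min asked, so birch should end as a stalled flask. First product then stays near Tuesday's last 3.4%, with Monday's at 3.5%. At 1.00 equiv, double product can't pass the substrate left, so this reckoning names substrate for birch.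

**Alder.** Its 4.00 equiv is more than the two additions take, so this reckoning names double product.

**Forecast.** The forecast agrees on substrate and double product and puts first product at 3.3%, slightly below this reckoning, on the ground that “The end state should not depend on concentration”.

**Result.** Birch ends with substrate 40.8%, ahead of double product 31.6%, and first product 3.40%. Alder ends with double product 98.9%. Birch already holds substrate 40.8% and coupling partner 0.0105% at 40.0 min, past its stall time of 18.0 min, and substrate still reads 40.8% at 80.0 min.

    substrate + coupling partner → first product (k = 0.0100 M⁻¹ s⁻¹)
    substrate + coupling partner → other mono adduct (k = 9.00 × 10⁻⁴ M⁻¹ s⁻¹)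
    coupling partner + first product → double product (k = 0.0540 M⁻¹ s⁻¹)
    coupling partner + other mono adduct → double product (k = 0.0130 M⁻¹ s⁻¹)
    2 coupling partner → self-condensation product (k = 0.00130 M⁻¹ s⁻¹)
    first product ⇌ isomer of the product (K = 6.30, k = 0.00840 s⁻¹)

**Leaner neighbour.** The scaling behind the stall time was tested at 1 equiv, so it gives no new time for a flask like birch with 0.600 equiv of coupling partner, where substrate is in excess. Birch's 18.0 min serves there as a rough scale, shorter than 80 min, so this neighbour is expected to be stalled by its end. At 80.0 min the neighbour holds coupling partner 0%, substrate 59.3% and first product 3.06%.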